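**Retrosynthetic overview**

- The biaryl bond (isoquinoline C7 to naphthalene C8') is cut last: C7 metalation between the two methoxy groups of the finished N-methyl-tetrahydroisoquinoline, then Negishi coupling with an 8'-bromonaphthalene. No ring is formed here.
- The nitrogen ring is closed as in the plant: an aryl 1,5-diketone (acetyl plus acetonyl on a dimethoxybenzene) is aminated at the acetonyl carbonyl by an (S)-selective transaminase (sets C3) and condenses onto the aryl ketone. cis-Selective hydride reduction then sets C1.
- That diketone comes from C-acetylation of 3,5-dimethoxyphenylacetone via a 2-benzopyrylium salt.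
- The methyl-bearing naphthalene ring (ring A) is closed by the biosynthetic intramolecular aldol condensation of a second 1,5-diketone, made by aryne acyl-alkylation of acetylacetone and brominated para to the methoxy group.
- Ring order: the hetero ring (steps 1–3) and naphthalene ring A (steps 4–6) are built in separate branches and joined in step 7.

Assumption: the SMILES fixes only C1 (R) and C3 (S, 1,3-cis) and gives no axial descriptor, so the biaryl axis is not controlled and any separable rotamers would be parted by chromatography at the end.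

**Route**

Step 1
Reactants: 1 1-(3,5-dimethoxyphenyl)propan-2-one
Product: 3 1-(2-acetyl-3,5-dimethoxyphenyl)propan-2-one, via benzopyrylium tetrafluoroborate 2 (not isolated)
Conditions: Ac2O, HBF4·OEt2, 0 °C to rt; then aq NaOAc, Et2O, rt
Reagents that add atoms: acetic anhydride, CC(=O)OC(C)=O; water, O
Why: Friedel–Crafts C-acetylation at the doubly activated position ortho to the acetonyl arm (both such positions are equivalent) is trapped by cyclodehydration as the 2-benzopyrylium salt, which blocks a second acylation and is reopened by water on work-up to the 1,5-diketone that mirrors the biosynthetic polyketide diketone.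

Step 2
Reactants: 3 1-(2-acetyl-3,5-dimethoxyphenyl)propan-2-one
Product: 5 (3S)-6,8-dimethoxy-1,3-dimethyl-3,4-dihydroisoquinoline, via amino ketone 4 (not isolated)
Conditions: (S)-selective ω-transaminase (Vibrio fluvialis type), pyridoxal 5'-phosphate, i-PrNH2, K2HPO4/KH2PO4 buffer pH 8, DMSO (10 vol%), 30 °C; then pH 11, extraction
Reagents that add atoms: isopropylamine, CC(C)N
Why: Biocatalytic transamination is expected to aminate only the unhindered benzyl methyl ketone (the di-ortho-substituted aryl ketone should be no substrate) and sets C3 as S under enzyme control, after which the amine condenses spontaneously onto the aryl ketone to the cyclic imine (transaminase-triggered cyclocondensation, the laboratory copy of the presumed biosynthetic amination and ring closure), which also pulls the transamination equilibrium.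

Step 3
Reactants: 5 (3S)-6,8-dimethoxy-1,3-dimethyl-3,4-dihydroisoquinoline
Product: 7 (1R,3S)-6,8-dimethoxy-1,2,3-trimethyl-1,2,3,4-tetrahydroisoquinoline, via secondary amine 6 (not isolated)
Conditions: NaBH4, MeOH, 0 °C; then aq HCHO, rt; then NaBH4, 0 °C to rt
Reagents that add atoms: formaldehyde, C=O
Why: Hydride reduction of the cyclic imine occurs on the face anti to the C3 methyl group, so both methyl groups end up pseudo-equatorial and C1 is set as R (1,3-cis, substrate control), and the secondary amine is then N-methylated in the same pot by reductive amination with formaldehyde.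

Step 4
Reactants: 8 3-methoxy-2-(trimethylsilyl)phenyl trifluoromethanesulfonate; 9 pentane-2,4-dione (acetylacetone)
Product: 11 1-(2-acetyl-3-methoxyphenyl)propan-2-one, via 3-methoxybenzyne 10 (not isolated)
Conditions: CsF, MeCN, 80 °C, 1 h
Reagents that add atoms: none
Why: Aryne acyl-alkylation (formal insertion of the aryne into a C–C bond of the 1,3-diketone): the enolate carbon adds to the aryne carbon remote from OMe, the aryl anion formed next to OMe attacks a carbonyl and the benzocyclobutenoxide fragments, which places acetyl ortho to OMe and acetonyl beside it, and the symmetric diketone leaves no choice of acyl group.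

Step 5
Reactants: 11 1-(2-acetyl-3-methoxyphenyl)propan-2-one
Product: 12 1-(2-acetyl-6-bromo-3-methoxyphenyl)propan-2-one
Conditions: NBS, (CF3)2CHOH, 0 °C to rt, dark
Reagents that add atoms: N-bromosuccinimide, O=C1CCC(=O)N1Br
Why: Electrophilic aromatic bromination goes para to the methoxy group (also meta to the acetyl group), the usual anisole preference over the ortho position, while neutral, acid-free, dark conditions should leave the ketone α-positions untouched.

Step 6
Reactants: 12 1-(2-acetyl-6-bromo-3-methoxyphenyl)propan-2-one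
Product: 14 1-bromo-4,5-dimethoxy-7-methylnaphthalene, via bromonaphthol 13 (not isolated)
Conditions: Cs2CO3, DMF, 70 °C; then MeI, rt
Reagents that add atoms: iodomethane, CI
Why: Intramolecular aldol condensation of the 1,5-diketone as in the polyketide pathway: the enolate of the aryl methyl ketone attacks the more electrophilic acetonyl carbonyl, dehydration and enolisation give the 1-naphthol with the methyl group in the new ring, and the naphthoxide is O-methylated in the same pot (Williamson ether synthesis).

Step 7
Reactants: 7 (1R,3S)-6,8-dimethoxy-1,2,3-trimethyl-1,2,3,4-tetrahydroisoquinoline; 14 1-bromo-4,5-dimethoxy-7-methylnaphthalene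
Product: 17 ancistrobrevine A, via aryllithium 15 (not isolated), via arylzinc chloride 16 (not isolated)
Conditions: 7, n-BuLi, TMEDA, THF, 0 °C; ZnCl2, THF, 0 °C to rt; then 14, Pd2(dba)3, SPhos, THF, 65 °C
Reagents that add atoms: none
Why: Directed ortho-metalation occurs at C7, the only position flanked by two methoxy groups, transmetalation gives a tolerant arylzinc, and Negishi coupling with a dialkylbiarylphosphine ligand joins the 2,6-dimethoxyaryl unit to the 1-naphthyl bromide without touching the two stereocentres.

**Compound list**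

1 | 1-(3,5-dimethoxyphenyl)propan-2-one | CC(=O)Cc1cc(OC)cc(OC)c1 | starting material
2 | 6,8-dimethoxy-1,3-dimethylisochromenylium (2-benzopyrylium) tetrafluoroborate | COc1cc(OC)c2c(C)[o+]c(C)cc2c1.F[B-](F)(F)F | intermediate
3 | 1-(2-acetyl-3,5-dimethoxyphenyl)propan-2-one | CC(=O)Cc1cc(OC)cc(OC)c1C(C)=O | intermediate
4 | 1-{2-[(2S)-2-aminopropyl]-4,6-dimethoxyphenyl}ethan-1-one | C[C@H](N)Cc1cc(OC)cc(OC)c1C(C)=O | intermediate
5 | (3S)-6,8-dimethoxy-1,3-dimethyl-3,4-dihydroisoquinoline | COc1cc(OC)c2c(c1)C[C@H](C)N=C2C | intermediate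
6 | (1R,3S)-6,8-dimethoxy-1,3-dimethyl-1,2,3,4-tetrahydroisoquinoline | COc1cc(OC)c2c(c1)C[C@H](C)N[C@@H]2C | intermediate
7 | (1R,3S)-6,8-dimethoxy-1,2,3-trimethyl-1,2,3,4-tetrahydroisoquinoline | COc1cc(OC)c2c(c1)C[C@H](C)N(C)[C@@H]2C | intermediate
8 | 3-methoxy-2-(trimethylsilyl)phenyl trifluoromethanesulfonate | COc1cccc(OS(=O)(=O)C(F)(F)F)c1[Si](C)(C)C | starting material
9 | pentane-2,4-dione (acetylacetone) | CC(=O)CC(C)=O | starting material
10 | 3-methoxybenzyne | COC1=CC=CC#C1 | intermediate
11 | 1-(2-acetyl-3-methoxyphenyl)propan-2-one | CC(=O)Cc1cccc(OC)c1C(C)=O | intermediate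
12 | 1-(2-acetyl-6-bromo-3-methoxyphenyl)propan-2-one | CC(=O)Cc1c(Br)ccc(OC)c1C(C)=O | intermediate
13 | 5-bromo-8-methoxy-3-methylnaphthalen-1-ol | Cc1cc(O)c2c(OC)ccc(Br)c2c1 | intermediate
14 | 1-bromo-4,5-dimethoxy-7-methylnaphthalene | Cc1cc(OC)c2c(OC)ccc(Br)c2c1 | intermediate
15 | [(1R,3S)-6,8-dimethoxy-1,2,3-trimethyl-1,2,3,4-tetrahydroisoquinolin-7-yl]lithium | COc1cc2c(c(OC)c1[Li])[C@@H](C)N(C)[C@@H](C)C2 | intermediate
16 | [(1R,3S)-6,8-dimethoxy-1,2,3-trimethyl-1,2,3,4-tetrahydroisoquinolin-7-yl]zinc chloride | COc1cc2c(c(OC)c1[Zn]Cl)[C@@H](C)N(C)[C@@H](C)C2 | intermediate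
17 | ancistrobrevine A, (1R,3S)-7-(4,5-dimethoxy-7-methylnaphthalen-1-yl)-6,8-dimethoxy-1,2,3-trimethyl-1,2,3,4-tetrahydroisoquinoline | COc1cc2c(c(OC)c1-c1ccc(OC)c3c(OC)cc(C)cc13)[C@@H](C)N(C)[C@@H](C)C2 | target

**Step count**

Total: 7 steps. Longest linear sequence: 4 steps (steps 1, 2, 3, 7 or steps 4, 5, 6, 7).

**Steps most likely to fail, with fallbacks**

Step 2. The enzyme may not accept an arylacetone carrying an ortho acetyl group, and the diketone can condense chemically with the amine donor to an N-isopropylisoquinolinium salt. The fallback sets out from 1 and comes back at 5, replacing the biocatalytic amination by an auxiliary-controlled reductive amination and a Bischler–Napieralski ring closure. Compound 1 is condensed with (S)-1-phenylethylamine (toluene, reflux, water removal) to (S)-N-[1-(3,5-dimethoxyphenyl)propan-2-ylidene]-1-phenylethanamine F1. This is hydrogenated (H2, Raney Ni, EtOH) to (2S)-1-(3,5-dimethoxyphenyl)-N-[(1S)-1-phenylethyl]propan-2-amine F2, whose hydrochloride is recrystallised to remove the minor diastereomer. Hydrogenolysis (H2, Pd/C, MeOH) gives (2S)-1-(3,5-dimethoxyphenyl)propan-2-amine F3, acetylation (Ac2O, Et3N, CH2Cl2) gives N-[(2S)-1-(3,5-dimethoxyphenyl)propan-2-yl]acetamide F4, and POCl3 in MeCN at reflux closes the ring to 5. Step 1 is then not needed and the route continues with step 3.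

Step 5. Bromination may attack a ketone α-position, or the ring may be too deactivated by the acetyl group. The fallback sets out from 11 and comes back at 13, moving the bromination to the naphthalene stage with the two rings electronically differentiated. Compound 11 is cyclised first (Cs2CO3, DMF, 70 °C) to 8-methoxy-3-methylnaphthalen-1-ol F5 and tosylated (TsCl, Et3N, DMAP, CH2Cl2) to 8-methoxy-3-methylnaphthalen-1-yl 4-methylbenzenesulfonate F6. With ring A deactivated by the sulfonate, NBS in MeCN should brominate ring B para to the methoxy group, giving 5-bromo-8-methoxy-3-methylnaphthalen-1-yl 4-methylbenzenesulfonate F7. Cleavage of the sulfonate (KOH, MeOH/THF, 60 °C) gives 13, which is methylated as in the second half of step 6.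

Step 7. The hindered, electron-rich arylzinc may protodemetalate or transmetalate poorly, and any lithiation regioisomer cannot be removed before coupling. The fallback sets out from 15 and 14 and comes back at 17, reversing the polarity of the union. Aryllithium 15 is quenched with I2 to the isolable (1R,3S)-7-iodo-6,8-dimethoxy-1,2,3-trimethyl-1,2,3,4-tetrahydroisoquinoline F8, whose regiochemistry can be checked and purified. Bromide 14 is converted (B2pin2, PdCl2(dppf), KOAc, dioxane, 90 °C) to 2-(4,5-dimethoxy-7-methylnaphthalen-1-yl)-4,4,5,5-tetramethyl-1,3,2-dioxaborolane F9. Suzuki–Miyaura coupling of the two (Pd(OAc)2, SPhos, K3PO4, toluene/water, 100 °C) gives 17.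

**Further compounds**

F1 | step 2 | (S)-N-[1-(3,5-dimethoxyphenyl)propan-2-ylidene]-1-phenylethanamine | CC(Cc1cc(OC)cc(OC)c1)=N[C@@H](C)c1ccccc1
F2 | step 2 | (2S)-1-(3,5-dimethoxyphenyl)-N-[(1S)-1-phenylethyl]propan-2-amine | C[C@H](N[C@@H](C)c1ccccc1)Cc1cc(OC)cc(OC)c1
F3 | step 2 | (2S)-1-(3,5-dimethoxyphenyl)propan-2-amine | C[C@H](N)Cc1cc(OC)cc(OC)c1
F4 | step 2 | N-[(2S)-1-(3,5-dimethoxyphenyl)propan-2-yl]acetamide | C[C@H](NC(C)=O)Cc1cc(OC)cc(OC)c1
F5 | step 5 | 8-methoxy-3-methylnaphthalen-1-ol | Cc1cc(O)c2c(OC)cccc2c1
F6 | step 5 | 8-methoxy-3-methylnaphthalen-1-yl 4-methylbenzenesulfonate | Cc1ccc(cc1)S(=O)(=O)Oc1cc(C)cc2cccc(OC)c12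
F7 | step 5 | 5-bromo-8-methoxy-3-methylnaphthalen-1-yl 4-methylbenzenesulfonate | Cc1ccc(cc1)S(=O)(=O)Oc1cc(C)cc2c(Br)ccc(OC)c12
F8 | step 7 | (1R,3S)-7-iodo-6,8-dimethoxy-1,2,3-trimethyl-1,2,3,4-tetrahydroisoquinoline | COc1cc2c(c(OC)c1I)[C@@H](C)N(C)[C@@H](C)C2
F9 | step 7 | 2-(4,5-dimethoxy-7-methylnaphthalen-1-yl)-4,4,5,5-tetramethyl-1,3,2-dioxaborolane | Cc1cc(OC)c2c(OC)ccc(B3OC(C)(C)C(C)(C)O3)c2c1
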